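(The runs are calculated on assumed constants; scatter was added.)

The chemist charging this flask with substrate wants to know when intermediate D stands highest and how long it stays close to that height.

| flask | substrate | remark | time |
|---|---|---|---|
| winter | 0.28 M | run made earlier |  |
| noon | 0.44 M | run made earlier |  |
| flask | 0.20 M |  | 15 d |

| run | time / d | intermediate D / % | target / % |
|---|---|---|---|
| winter | 0.333 | 13.9 | 0.8 |
| winter | 0.625 | 19.1 | 0 |
| winter | 1.25 | 20.8 | 0 |
| winter | 3.00 | 17.2 | 2.4 |
| winter | 6.00 | 11.5 | 2.2 |
| winter | 12.0 | 4.1 | 2.4 |
| noon | 0.333 | 12.4 | 0 |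
| noon | 0.625 | 17.8 | 0 |
| noon | 1.25 | 16.5 | 0.6 |
| noon | 3.00 | 12.2 | 0.6 |
| noon | 6.00 | 8.1 | 1.8 |
| noon | 12.0 | 3.7 | 2.5 |

(scatter of a reading: 1 percentage point)

- when, up to 15 d, the flask holds most intermediate D
- the amount of intermediate D, in percent of the substrate charged, at that time
- earliest time at which at least nineteen twentieths of that best amount are there, in d
- latest time at which they still are, in d

- what was read earlier has a scatter of 1 percentage point, one standard deviation

The highest reading of D falls from 20.8% in the winter run to 17.8% in the noon run, whose charge is larger. Suppose a step taking one molecule makes D while a rival step takes two; the rival's rate over the maker's then grows with the charge. So take the peak as a dilute ceiling divided by one plus a crowding number, the charge over a crowding concentration. The two peaks give that concentration as 0.669 M and the ceiling as 29.5%.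

For this flask the number is 0.299, so I expect 22.7%, with the top near the time of winter's highest reading, 1.25 d. Two peaks spent on two constants test nothing. The late fall can test it: from 3.00 d to 12.0 d, D falls by 0.159 d⁻¹ in winter and 0.133 d⁻¹ at noon. With a scatter of 1 percentage point, that gap shows no trend with charge, so the fall needs its own constant.

The forecast, higher than my figure, gives 25.6% at 1.25 d, with the asked window from 0.75 d to 2.05 d, its rule “inferred, not proven”.

    intermediate D ⇌ substrate (k = 4.49 × 10⁻⁴ min⁻¹)
    substrate ⇌ intermediate A (K = 0.545, k = 1.21 × 10⁻⁴ min⁻¹)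
    intermediate A ⇌ intermediate C (K = 26.0, k = 1.18 × 10⁻⁴ min⁻¹)
    2 substrate → homo dimer (k = 3.85 × 10⁻⁴ M⁻¹ min⁻¹)
    substrate + intermediate D → side product (k = 0.00231 M⁻¹ min⁻¹)
    intermediate A ⇌ intermediate D (K = 1.82, k = 1.20 × 10⁻⁴ min⁻¹)
    substrate → decomposition product (k = 2.09 × 10⁻⁷ min⁻¹)
    intermediate B ⇌ target (K = 0.535, k = 0.00680 min⁻¹)
    substrate → intermediate B (k = 2.71 × 10⁻⁵ min⁻¹)

The flask reaches 24.3% at 1.33 d, with the asked window from 0.880 d to 2.00 d; that best is 1.6 points above my 22.7%. At 0.080 M the number is 0.120, which gives 26.3%, but that neighbour flask reaches 30.3%, above even my ceiling of 29.5%. In this flask, D is made 4.91 times faster than it is used up at 0.325 d, each step taken net, and at the best time 34.0% of the substrate remains. By 15.0 d the substrate stands at 5.28%, D at 5.47% and side product, whose percentage counts two, at 47.5%.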